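- Read at 3.0 min, each flask is one number, and you must choose which recipe to charge next.

| flask | substrate | partner | initiator | remark | time |
|---|---|---|---|---|---|
| south-west | 0.10 M (fed, over 30 s) | 0.099 M | 1 mM | run made earlier |  |
| south | 0.10 M (fed, over 30 s) | 0.34 M | 1 mM | run made earlier |  |
| north-west | 0.16 M (fed, over 30 s) | 0.30 M | 1 mM | run made earlier |  |
| Thursday's | 0.10 M (fed, over 30 s) | 0.300 M | 1.0 mM |  | 3.0 min |
| Sunday's | 0.30 M (fed, over 120 s) | 0.150 M | 1.0 mM |  | 3.0 min |
| Tuesday's | 0.40 M (fed, over 120 s) | 0.300 M | 1.0 mM |  | 3.0 min |
| Saturday's | 0.10 M (fed, over 30 s) | 0.0800 M | 1.0 mM |  | 3.0 min |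
| Monday's | 0.10 M (fed, over 120 s) | 0.300 M | 1.0 mM |  | 3.0 min |
| Friday's | 0.40 M (fed, over 20 s) | 0.300 M | 1.0 mM |  | 3.0 min |

| run | time / min | target / % | substrate / % |
|---|---|---|---|
| south-west | 0.833 | 68.6 | 31.1 |
| south-west | 1.50 | 70.6 | 27.8 |
| south-west | 2.50 | 72.2 | 27.3 |
| south-west | 3.00 | 72.1 | 27.6 |
| south | 0.250 | 51.3 | 0.4 |
| south | 0.500 | 99.6 | 0 |
| south | 1.33 | 100.9 | 1.0 |
| south | 3.00 | 100.7 | 0.3 |
| north-west | 0.833 | 101.1 | 0.6 |
| north-west | 1.50 | 100.5 | 0.1 |
| north-west | 2.50 | 100.3 | 0 |
| north-west | 3.00 | 100.4 | 0 |

(standard deviation of a reading: 0.5 percentage points)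

- the flasks put in order of amount of target, in percent of the substrate charged, best first, at 3.0 min (Thursday's / Sunday's / Tuesday's / Saturday's / Monday's / Friday's)
- the amount of target, in percent of the substrate charged of the flask you put first, at 3.0 min
- the amount of target, in percent of the substrate charged of the flask you put last, at 3.0 min

- The south-west run has stopped: target reads 72.2% at 2.50 min and 72.1% at 3.00 min, with substrate still at 27.6%.
- The south run, with 0.34 M of partner against 0.099 M, reaches 100.7%. So partner acts as the limiting reagent in the south-west run, and it is being lost beside the chain.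
- Suppose that substrate stands in the flask and that the level of first chain carrier is steady. Partner then meets two pseudo-first-order losses: kc[partner] into target, where kc is the constant of the step of partner with first chain carrier times that level, and k[partner] into decomposed reagent, where k is the decay constant.
- Divide one rate by the other and time drops out. While those suppositions hold, target per partner spent is φ = kc/(kc + k).
- The south-west plateau gives a reading of φ = 0.728, the partner yield.
- My rule, for 1.0 mM of initiator, is that the expected target, as a share of the substrate charged, is φ × partner/substrate, held at 100%. On a tie, the shorter feed goes first, because partner decays for longer under the longer feed.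
- Thursday's and Monday's both reckon to 2.18, so both are held at 100%, and Thursday's goes ahead on its 30 s feed.
- Saturday's gives 58.3%.
- Friday's and Tuesday's tie at 54.6%, and Friday's goes ahead on its 20 s feed.
- Sunday's gives 36.4%, the lowest reckoning.
- So you charge Thursday's.
- The forecast says Thursday's > Monday's > Saturday's > Friday's > Tuesday's > Sunday's, with 100% first and 33% last, on the ground that “any faster feed piles up substrate”. Its order is the same as mine, but its Sunday's figure stands below my 36.4%.
- The flasks give Thursday's > Monday's > Saturday's > Friday's > Tuesday's > Sunday's, with >99.9% first and 32.8% last.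

    initiator → 2 initiating radical (k = 0.00390 /s)
    substrate + initiating radical → capped initiator + first chain carrier (k = 7.97 × 10⁵ /M/s)
    partner + first chain carrier → target + second chain carrier (k = 2.10 × 10⁵ /M/s)
    substrate + second chain carrier → by-product + first chain carrier (k = 2.44 × 10⁵ /M/s)
    2 first chain carrier → ended chains (k = 7.00 × 10⁷ /M/s)
    partner → decomposed reagent (k = 0.0172 /s)

- Friday's gives 55.0% against the reckoned 54.6%, Tuesday's gives 44.0% against that same figure, and Sunday's gives 32.8% against 36.4%. Now take a neighbour of Sunday's, charged with 0.51 M of substrate and otherwise unchanged. The same reckoning, φ × 0.150 M/0.51 M, gives 21.4%. That neighbour flask gives 21.1% of target at 3.00 min, with partner at 0% and substrate at 78.7%.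

The earlier runs and the new flask come from a simulation for substances that don't exist.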